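**Strategy**

The route rests on disconnecting the dihydrofuran ring (O1–C2–C3–C3a–C7a, benzofuran numbering) at both bonds to C2. C3 is a benzylic CH2 ortho to the ring oxygen, the retron of an ortho-quinone methide (C7a=O, C3a=C3H2), and C2, the only stereocentre, is a one-carbon unit. A formal [4+1] annulation of this quinone methide with a chiral allylic sulfonium ylide forms C3–C2 and O1–C2 in one operation, sets C2 and closes the last ring of the skeleton. Its precursor is the complete benzyl-protected isoflavone bearing a free 4'-phenol and an ortho CH2NMe3+ group; the isopropenyl group so introduced is hydrated afterwards.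

Key step: step 9

Assumption: 4 and both enantiomers of isothiocineole are taken as catalogue compounds, and the usual ylide model for this sulfide (isopropenyl syn to the sulfur lone pair, attack on the face remote from the gem-dimethyl bridge) is taken to call for the (1S,4S,5S)-sulfide; if a model reaction shows the opposite sense, the (1R,4R,5R)-sulfide is used in the same way.

**Route**

Step 1
Reactants: 1 2,6-dihydroxybenzaldehyde
Product: 2 2-(benzyloxy)-6-hydroxybenzaldehyde
Conditions: BnBr (1.0 equiv), K2CO3, acetone, 50 °C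
Reagents that add atoms: benzyl bromide, BrCc1ccccc1
Why: Williamson etherification; with one equivalent of benzyl bromide the non-chelated hydroxyl reacts, and the remaining OH, then locked in a hydrogen bond to the aldehyde, is much less nucleophilic.

Step 2
Reactants: 2 2-(benzyloxy)-6-hydroxybenzaldehyde
Product: 3 2-(benzyloxy)-3-bromo-6-hydroxybenzaldehyde
Conditions: NBS (1.0 equiv), MeCN, 0 °C
Reagents that add atoms: N-bromosuccinimide, O=C1CCC(=O)N1Br
Why: Electrophilic aromatic bromination, expected para to the free phenol (C3, also ortho to the benzyloxy group), the aldehyde deactivating C4.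

Step 3
Reactants: 4 1-[2,4-bis(benzyloxy)-6-hydroxyphenyl]ethan-1-one
Product: 5 (E)-1-[2,4-bis(benzyloxy)-6-hydroxyphenyl]-3-(dimethylamino)prop-2-en-1-one
Conditions: DMF dimethyl acetal, toluene, 100 °C
Reagents that add atoms: N,N-dimethylformamide dimethyl acetal, COC(OC)N(C)C
Why: Condensation of the methyl ketone with the amide acetal should give the enaminone, with the chelated phenol left free.

Step 4
Reactants: 5 (E)-1-[2,4-bis(benzyloxy)-6-hydroxyphenyl]-3-(dimethylamino)prop-2-en-1-one
Product: 6 5,7-bis(benzyloxy)-3-iodo-4H-chromen-4-one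
Conditions: I2, MeOH, rt
Reagents that add atoms: iodine, II
Why: Iodine-mediated enaminone cyclisation: iodination of the α-carbon, 6-endo addition of the phenol to the iminium carbon and loss of dimethylamine close the pyranone as the 3-iodochromone.

Step 5
Reactants: 3 2-(benzyloxy)-3-bromo-6-hydroxybenzaldehyde; 6 5,7-bis(benzyloxy)-3-iodo-4H-chromen-4-one
Product: 8 2-(benzyloxy)-3-[5,7-bis(benzyloxy)-4-oxo-4H-chromen-3-yl]-6-hydroxybenzaldehyde, via pinacol boronate 7 (not isolated)
Conditions: B2pin2, Pd(dppf)Cl2 (5 mol%), KOAc, 1,4-dioxane, 90 °C; then 6, aq. K2CO3, 80 °C (one pot)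
Reagents that add atoms: bis(pinacolato)diboron, CC1(C)OB(OC1(C)C)B1OC(C)(C)C(C)(C)O1 (its Bpin group is carried only by intermediate 7 and is lost again in the coupling)
Why: Miyaura borylation of the aryl bromide followed in the same flask by Suzuki–Miyaura coupling with the reactive C3–I bond of the iodochromone, the standard isoflavone assembly, which tolerates the phenol and the aldehyde.

Step 6
Reactants: 8 2-(benzyloxy)-3-[5,7-bis(benzyloxy)-4-oxo-4H-chromen-3-yl]-6-hydroxybenzaldehyde
Product: 9 5,7-bis(benzyloxy)-3-{2-(benzyloxy)-3-[(dimethylamino)methyl]-4-hydroxyphenyl}-4H-chromen-4-one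
Conditions: Me2NH (2 M in THF), NaBH(OAc)3, AcOH, 1,2-dichloroethane, rt
Reagents that add atoms: dimethylamine, CNC
Why: Reductive amination (iminium formation assisted by the ortho-hydroxyl, hydride from triacetoxyborohydride), a reductant that should leave the chromone untouched.

Step 7
Reactants: 9 5,7-bis(benzyloxy)-3-{2-(benzyloxy)-3-[(dimethylamino)methyl]-4-hydroxyphenyl}-4H-chromen-4-one
Product: 10 {2-(benzyloxy)-3-[5,7-bis(benzyloxy)-4-oxo-4H-chromen-3-yl]-6-hydroxyphenyl}-N,N,N-trimethylmethanaminium iodide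
Conditions: MeI (excess), MeCN, rt, dark
Reagents that add atoms: iodomethane, CI
Why: Menshutkin quaternisation of the tertiary amine; without added base the phenol is not methylated, and the salt is the latent ortho-quinone methide.

Step 8
Reactants: 11 (1S,4S,5S)-4,7,7-trimethyl-6-thiabicyclo[3.2.1]octane (isothiocineole); 12 3-bromo-2-methylprop-1-ene
Product: 13 (1S,4S,5S)-4,7,7-trimethyl-6-(2-methylprop-2-en-1-yl)-6-thiabicyclo[3.2.1]octan-6-ium tetrafluoroborate (allyl group on the exo lone pair of sulfur)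
Conditions: NaBF4, CH2Cl2/H2O, rt
Reagents that add atoms: sodium tetrafluoroborate, [Na+].F[B-](F)(F)F
Why: S-Alkylation of the sulfide by the allylic bromide on its less hindered lone pair, driven by exchange of bromide for the non-nucleophilic tetrafluoroborate.

Step 9
Reactants: 10 {2-(benzyloxy)-3-[5,7-bis(benzyloxy)-4-oxo-4H-chromen-3-yl]-6-hydroxyphenyl}-N,N,N-trimethylmethanaminium iodide; 13 (1S,4S,5S)-4,7,7-trimethyl-6-(2-methylprop-2-en-1-yl)-6-thiabicyclo[3.2.1]octan-6-ium tetrafluoroborate
Product: 16 5,7-bis(benzyloxy)-3-[(2R)-4-(benzyloxy)-2-(prop-1-en-2-yl)-2,3-dihydro-1-benzofuran-5-yl]-4H-chromen-4-one, via o-quinone methide 14 (not isolated), via sulfonium phenolate betaine 15 (not isolated)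
Conditions: 13 (1.5 equiv), Cs2CO3 (3.5 equiv), MeCN/CH2Cl2, −20 °C to rt
Reagents that add atoms: none
Why: Carbonate deprotonates the phenol of 10, the zwitterion expels trimethylamine to give the ortho-quinone methide 14 (C7a=O, C3a=C3H2), and the allylic sulfonium ylide made from 13 adds through its α-carbon to the exocyclic CH2 (C3–C2 bond), rearomatisation making this addition irreversible; the phenoxide of betaine 15 then displaces the sulfide at C2 (O1–C2 bond). The closest known reaction type is the sulfur-ylide [4+1] annulation of ortho-quinone methides to 2,3-dihydrobenzofurans, combined with the chiral-sulfide ylide control known from asymmetric epoxidation, aziridination and cyclopropanation. The ring closes 5-exo-tet by SN2 with inversion at C2. C2 is controlled by the sulfonium group: the ylide should react from the conformer with the isopropenyl group syn to the sulfur lone pair and on the face remote from the gem-dimethyl bridge, and as 15 holds no acidic C–H the centre cannot erode before closure. The step needs α- rather than γ-attack of the allyl ylide and closure on O4' rather than on O2' or O-allylation of the phenoxide. These are secured by the 2-methyl group and the charge at the α-carbon, by the benzyl ether on O2', and by the electron-rich ring, which releases the quinone methide fast and keeps the phenoxide short-lived.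

Step 10
Reactants: 16 5,7-bis(benzyloxy)-3-[(2R)-4-(benzyloxy)-2-(prop-1-en-2-yl)-2,3-dihydro-1-benzofuran-5-yl]-4H-chromen-4-one
Product: 17 5,7-bis(benzyloxy)-3-[(2R)-4-(benzyloxy)-2-(2-hydroxypropan-2-yl)-2,3-dihydro-1-benzofuran-5-yl]-4H-chromen-4-one
Conditions: Co(acac)2 (20 mol%), PhSiH3, O2 (1 atm), THF, rt; then aq. Na2S2O3
Reagents that add atoms: dioxygen, O=O
Why: Mukaiyama hydration: hydrogen-atom transfer from cobalt hydride to the 1,1-disubstituted alkene gives the tertiary radical, which is trapped by O2 and reduced to the Markovnikov tertiary alcohol, while the electron-poor C2=C3 bond of the chromone should react much more slowly and C2 of the benzofuran is not touched.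

Step 11
Reactants: 17 5,7-bis(benzyloxy)-3-[(2R)-4-(benzyloxy)-2-(2-hydroxypropan-2-yl)-2,3-dihydro-1-benzofuran-5-yl]-4H-chromen-4-one
Product: 18 5,7-dihydroxy-3-[(2R)-4-hydroxy-2-(2-hydroxypropan-2-yl)-2,3-dihydro-1-benzofuran-5-yl]-4H-chromen-4-one
Conditions: H2 (1 atm), 10% Pd/C, EtOAc/MeOH, rt, stopped after uptake of 3 equiv
Reagents that add atoms: none
Why: Hydrogenolysis of the three benzyl ethers; the non-benzylic C2–O1 bond and the tertiary alcohol are inert, and stopping at three equivalents should keep the chromone double bond.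

**Compound list**

1 | 2,6-dihydroxybenzaldehyde | O=Cc1c(O)cccc1O | starting material
2 | 2-(benzyloxy)-6-hydroxybenzaldehyde | O=Cc1c(O)cccc1OCc1ccccc1 | intermediate
3 | 2-(benzyloxy)-3-bromo-6-hydroxybenzaldehyde | O=Cc1c(O)ccc(Br)c1OCc1ccccc1 | intermediate
4 | 1-[2,4-bis(benzyloxy)-6-hydroxyphenyl]ethan-1-one | CC(=O)c1c(O)cc(OCc2ccccc2)cc1OCc1ccccc1 | starting material
5 | (E)-1-[2,4-bis(benzyloxy)-6-hydroxyphenyl]-3-(dimethylamino)prop-2-en-1-one | CN(C)/C=C/C(=O)c1c(O)cc(OCc2ccccc2)cc1OCc1ccccc1 | intermediate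
6 | 5,7-bis(benzyloxy)-3-iodo-4H-chromen-4-one | O=c1c(I)coc2cc(OCc3ccccc3)cc(OCc3ccccc3)c12 | intermediate
7 | 2-(benzyloxy)-6-hydroxy-3-(4,4,5,5-tetramethyl-1,3,2-dioxaborolan-2-yl)benzaldehyde (not isolated) | O=Cc1c(O)ccc(B2OC(C)(C)C(C)(C)O2)c1OCc1ccccc1 | intermediate
8 | 2-(benzyloxy)-3-[5,7-bis(benzyloxy)-4-oxo-4H-chromen-3-yl]-6-hydroxybenzaldehyde | O=Cc1c(O)ccc(-c2coc3cc(OCc4ccccc4)cc(OCc4ccccc4)c3c2=O)c1OCc1ccccc1 | intermediate
9 | 5,7-bis(benzyloxy)-3-{2-(benzyloxy)-3-[(dimethylamino)methyl]-4-hydroxyphenyl}-4H-chromen-4-one | CN(C)Cc1c(O)ccc(-c2coc3cc(OCc4ccccc4)cc(OCc4ccccc4)c3c2=O)c1OCc1ccccc1 | intermediate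
10 | {2-(benzyloxy)-3-[5,7-bis(benzyloxy)-4-oxo-4H-chromen-3-yl]-6-hydroxyphenyl}-N,N,N-trimethylmethanaminium iodide | C[N+](C)(C)Cc1c(O)ccc(-c2coc3cc(OCc4ccccc4)cc(OCc4ccccc4)c3c2=O)c1OCc1ccccc1.[I-] | intermediate
11 | (1S,4S,5S)-4,7,7-trimethyl-6-thiabicyclo[3.2.1]octane (isothiocineole) | C[C@H]1CC[C@H]2C[C@@H]1SC2(C)C | starting material
12 | 3-bromo-2-methylprop-1-ene | C=C(C)CBr | starting material
13 | (1S,4S,5S)-4,7,7-trimethyl-6-(2-methylprop-2-en-1-yl)-6-thiabicyclo[3.2.1]octan-6-ium tetrafluoroborate, exo S-allyl | C[C@H]1CC[C@H]2C[C@@H]1[S@+](CC(C)=C)C2(C)C.F[B-](F)(F)F | intermediate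
14 | 5,7-bis(benzyloxy)-3-[2-(benzyloxy)-3-methylidene-4-oxocyclohexa-1,5-dien-1-yl]-4H-chromen-4-one (o-quinone methide, not isolated) | C=C1C(=O)C=CC(-c2coc3cc(OCc4ccccc4)cc(OCc4ccccc4)c3c2=O)=C1OCc1ccccc1 | intermediate
15 | sulfonium phenolate betaine from addition of the ylide α-carbon to the CH2 of 14 (not isolated) | C[C@H]1CC[C@H]2C[C@@H]1[S@+]([C@@H](Cc3c([O-])ccc(-c4coc5cc(OCc6ccccc6)cc(OCc6ccccc6)c5c4=O)c3OCc3ccccc3)C(C)=C)C2(C)C | intermediate
16 | 5,7-bis(benzyloxy)-3-[(2R)-4-(benzyloxy)-2-(prop-1-en-2-yl)-2,3-dihydro-1-benzofuran-5-yl]-4H-chromen-4-one | C=C(C)[C@H]1Cc2c(ccc(-c3coc4cc(OCc5ccccc5)cc(OCc5ccccc5)c4c3=O)c2OCc2ccccc2)O1 | intermediate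
17 | 5,7-bis(benzyloxy)-3-[(2R)-4-(benzyloxy)-2-(2-hydroxypropan-2-yl)-2,3-dihydro-1-benzofuran-5-yl]-4H-chromen-4-one | CC(C)(O)[C@H]1Cc2c(ccc(-c3coc4cc(OCc5ccccc5)cc(OCc5ccccc5)c4c3=O)c2OCc2ccccc2)O1 | intermediate
18 | 5,7-dihydroxy-3-[(2R)-4-hydroxy-2-(2-hydroxypropan-2-yl)-2,3-dihydro-1-benzofuran-5-yl]-4H-chromen-4-one | CC(C)(O)[C@H]1Cc2c(ccc(-c3coc4cc(O)cc(O)c4c3=O)c2O)O1 | target

**Step count**

Total step count: 11. Longest linear sequence: 8 steps (1, 2, 5, 6, 7, 9, 10, 11).

**Steps most likely to fail**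

Step 9. The allyl ylide may add through its γ-carbon, the phenoxide may be O-allylated by the sulfonium salt before the quinone methide is released, or the facial selectivity on the unsubstituted methylene may be low. The fallback sets out from 10 and comes back at 17, leaving out 16. The quinone methide is released from 10 as before (Cs2CO3) but is intercepted by 4,4,5,5-tetramethyl-2-(2-methylprop-1-en-1-yl)-1,3,2-dioxaborolane with a catalytic biaryl diol, a conjugate addition of an alkenylboronate to an ortho-quinone methide, to give the ortho-prenyl phenol F1. Acetylation (Ac2O, pyridine) gives the aryl acetate F2. Shi epoxidation of its trisubstituted alkene with the ketone enantiomeric to the D-fructose-derived catalyst (Oxone, K2CO3 buffer, MeCN/dimethoxymethane/H2O, 0 °C) should give the (S)-epoxide F3. K2CO3 in MeOH then removes the acetate, and the phenoxide opens the epoxide 5-exo-tet at the secondary carbon with inversion, which should give 17 with the (R)-centre and the tertiary alcohol in place.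

Step 5. The para-hydroxyaryl boronate may protodeboronate, or the salicylaldehyde may sequester the catalyst, so that the one-pot coupling stalls. The fallback sets out from 3 and comes back at 8. The phenol is masked as the methoxymethyl ether F4 (MOMCl, iPr2NEt, CH2Cl2), the bromide is borylated and the boronate F5 is isolated, and coupling with 6 (Pd(dppf)Cl2, aq. K2CO3, dioxane) gives the protected biaryl F6. HCl in MeOH then removes the acetal and returns 8.

Step 2. Bromination may occur ortho instead of para to the free hydroxyl, or twice. The fallback sets out from 1 and comes back at 3, leaving out 2. Bromination of 1 itself (NBS, 1.0 equiv, MeCN, 0 °C) can give only one monobromide, 3-bromo-2,6-dihydroxybenzaldehyde F7, because the two activated positions are equivalent by symmetry. A Mitsunobu benzylation (BnOH, PPh3, DIAD, THF) should then select the more acidic hydroxyl flanked by bromine, the other staying chelated to the aldehyde, and give 3.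

**Further compounds**

F1 | step 9 | 5,7-bis(benzyloxy)-3-[2-(benzyloxy)-4-hydroxy-3-(3-methylbut-2-en-1-yl)phenyl]-4H-chromen-4-one | CC(C)=CCc1c(O)ccc(-c2coc3cc(OCc4ccccc4)cc(OCc4ccccc4)c3c2=O)c1OCc1ccccc1
F2 | step 9 | 3-(benzyloxy)-4-[5,7-bis(benzyloxy)-4-oxo-4H-chromen-3-yl]-2-(3-methylbut-2-en-1-yl)phenyl acetate | CC(C)=CCc1c(OC(C)=O)ccc(-c2coc3cc(OCc4ccccc4)cc(OCc4ccccc4)c3c2=O)c1OCc1ccccc1
F3 | step 9 | 3-(benzyloxy)-4-[5,7-bis(benzyloxy)-4-oxo-4H-chromen-3-yl]-2-{[(2S)-3,3-dimethyloxiran-2-yl]methyl}phenyl acetate | CC(=O)Oc1ccc(-c2coc3cc(OCc4ccccc4)cc(OCc4ccccc4)c3c2=O)c(OCc2ccccc2)c1C[C@@H]1OC1(C)C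
F4 | step 5 | 2-(benzyloxy)-3-bromo-6-(methoxymethoxy)benzaldehyde | O=Cc1c(OCOC)ccc(Br)c1OCc1ccccc1
F5 | step 5 | 2-(benzyloxy)-6-(methoxymethoxy)-3-(4,4,5,5-tetramethyl-1,3,2-dioxaborolan-2-yl)benzaldehyde | O=Cc1c(OCOC)ccc(B2OC(C)(C)C(C)(C)O2)c1OCc1ccccc1
F6 | step 5 | 2-(benzyloxy)-3-[5,7-bis(benzyloxy)-4-oxo-4H-chromen-3-yl]-6-(methoxymethoxy)benzaldehyde | O=Cc1c(OCOC)ccc(-c2coc3cc(OCc4ccccc4)cc(OCc4ccccc4)c3c2=O)c1OCc1ccccc1
F7 | step 2 | 3-bromo-2,6-dihydroxybenzaldehyde | O=Cc1c(O)ccc(Br)c1O
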